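**Plan**

1. Retrosynthesis: the C6–C(=O) bond of ring A is cut first (C6 aryllithium from a C6 bromide plus the Weinreb amide of the ring-B propanoic acid). The pyran is then cut at both C2–CH3 bonds and at O1–C2, which leads back to a coumarin. Next comes the C8–CH2 prenyl bond (Claisen shift from a 7-O-(1,1-dimethylallyl) ether), and last the coumarin itself (C4–C4a and the lactone C–O bond, from 4-bromoresorcinol and ethyl propiolate).
2. Enabling feature: C2 of the pyran ring is quaternary, carries two methyl groups and O1, and sits beside the cis C3=C4 alkene. This is what a coumarin lactone carbonyl carbon becomes after taking up two methyl nucleophiles and reclosing at O1.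
3. Forward order: the lactone ring is made first; prenyl is placed at C8 while bromine blocks C6; the 7-OH is masked as a MOM ether; the lactone is turned into the 2,2-dimethylpyran; the side chain is joined at C6 through the bromine; both MOM groups are removed together.
4. Stereochemistry: the target has no stereocentre. The C3=C4 alkene is cis because it is endocyclic throughout, and the prenyl alkene carries two identical methyl groups.

Key step: step 6

Remark: the SMILES shows no stereocentre, so the target is treated as achiral; the transient species 7 and 18 each carry one stereocentre, form as racemates and lose it within the same step. Chromene numbering (O1, C2 to C8a) is used throughout; ring A is the benzene ring of the chromene, ring B the 4-hydroxyphenyl ring; MOM = methoxymethyl.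

**Route**

Step 1
Reactants: 1 4-bromoresorcinol; 2 ethyl propiolate
Product: 3 6-bromo-7-hydroxy-2H-chromen-2-one
Conditions: ZnCl2 (1 equiv), dioxane, 100 °C
Reagents that add atoms: none
Why: Pechmann-type coumarin synthesis in its propiolate variant: the ZnCl2-activated alkyne is attacked by C6 of 1 (para to one hydroxyl, ortho to the other, away from bromine) and the resulting cis-cinnamate lactonizes onto the ortho hydroxyl, which places bromine at C6 and the free hydroxyl at C7 without ambiguity.

Step 2
Reactants: 3 6-bromo-7-hydroxy-2H-chromen-2-one; 4 3-chloro-3-methylbut-1-yne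
Product: 5 6-bromo-7-[(2-methylbut-3-yn-2-yl)oxy]-2H-chromen-2-one
Conditions: CuCl2·2H2O (cat.), DBU, MeCN, 0 °C
Reagents that add atoms: 3-chloro-3-methylbut-1-yne (4), CC(C)(Cl)C#C
Why: Copper-catalysed propargylic etherification (substitution of the tertiary propargylic chloride through a copper acetylide) is effective for acidic, weakly nucleophilic phenols such as 7-hydroxycoumarins and runs at 0 °C, far below the temperature at which the aryl propargyl ether would rearrange.

Step 3
Reactants: 5 6-bromo-7-[(2-methylbut-3-yn-2-yl)oxy]-2H-chromen-2-one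
Product: 6 6-bromo-7-[(2-methylbut-3-en-2-yl)oxy]-2H-chromen-2-one
Conditions: H2 (1 atm), Pd/CaCO3 poisoned with Pb(OAc)2 (Lindlar catalyst), quinoline, EtOAc, rt
Reagents that add atoms: none
Why: Lindlar semihydrogenation of the terminal alkyne stops at the alkene on the poisoned catalyst, which leaves the aryl bromide and the conjugated lactone alkene untouched.

Step 4
Reactants: 6 6-bromo-7-[(2-methylbut-3-en-2-yl)oxy]-2H-chromen-2-one
Product: 8 6-bromo-7-hydroxy-8-(3-methylbut-2-enyl)-2H-chromen-2-one, via ortho-dienone 7 (not isolated)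
Conditions: PhNEt2, 130–140 °C
Reagents that add atoms: none
Why: Aromatic Claisen rearrangement ([3,3]-sigmatropic shift) of the tertiary allyl aryl ether: with C6 blocked by bromine the allyl unit can only arrive, inverted to a 3-methylbut-2-enyl group, at C8, and dienone 7 tautomerizes to the phenol.

Step 5
Reactants: 8 6-bromo-7-hydroxy-8-(3-methylbut-2-enyl)-2H-chromen-2-one
Product: 9 6-bromo-7-(methoxymethoxy)-8-(3-methylbut-2-enyl)-2H-chromen-2-one
Conditions: MOMCl, i-Pr2NEt, CH2Cl2, 0 °C to rt
Reagents that add atoms: chloromethyl methyl ether (MOMCl), COCCl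
Why: Williamson-type O-alkylation of the acidic 7-OH with the reactive chloromethyl ether gives an acetal that keeps the lactone carbonyl electrophilic in step 6 (no vinylogous phenoxide), cannot migrate from oxygen to a neighbouring carbanion as a silyl group would, and later chelates the C6 aryllithium.

Step 6
Reactants: 9 6-bromo-7-(methoxymethoxy)-8-(3-methylbut-2-enyl)-2H-chromen-2-one; 10 methyllithium
Product: 13 6-bromo-7-(methoxymethoxy)-2,2-dimethyl-8-(3-methylbut-2-enyl)-2H-chromene, via Z-enone lithium phenoxide 11 (not isolated), via Z-allylic tertiary alcohol 12 (not isolated)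
Conditions: MeLi (3.5 equiv), THF, −78 → 0 °C; AcOH quench; then PPTS (cat.), MgSO4, CH2Cl2, rt
Reagents that add atoms: methyllithium (10), [Li]C
Why: MeLi attacks the lactone carbonyl C2 in a 1,2 sense, the tetrahedral adduct opens to the Z-enone phenoxide 11, and a second MeLi adds to the ketone, so that both C2–CH3 bonds are in place in the Z-allylic tertiary alcohol 12 obtained on AcOH quench. With catalytic PPTS the tertiary allylic hydroxyl ionizes to a cation spread over C2–C3–C4 and the electron-rich ring A, and the phenol oxygen O1, kept within reach by the Z alkene, bonds to C2. The closest known reaction type is the conversion of coumarins into 2,2-dimethyl-2H-chromenes by double addition of a methyl Grignard or methyllithium reagent followed by acid cyclodehydration. The pyran ring closes in a six-membered mode by oxygen attack at the terminus of the allyl cation (6-endo with respect to the C3=C4 alkene of the product, equivalent to oxa-6π closure of the ortho-quinone methide); no stereocentre is created, and the C3=C4 alkene stays cis because it is inherited from the lactone ring. The step needs 1,2- over 1,4-addition and an untouched C6–Br bond: hard MeLi at −78 °C prefers the carbonyl, the MOM ether avoids a deactivating vinylogous 7-phenoxide, and bromine–lithium exchange by MeLi is slow at this temperature. In the closure only O1 can reach the cation, and PPTS is too weak to protonate the prenyl alkene or cleave the MOM acetal.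

Step 7
Reactants: 14 3-(4-hydroxyphenyl)propanoic acid
Product: 15 3-(4-hydroxyphenyl)-N-methoxy-N-methylpropanamide
Conditions: MeNHOMe·HCl, EDC·HCl, HOBt (cat.), Et3N, CH2Cl2, 0 °C to rt
Reagents that add atoms: N,O-dimethylhydroxylamine hydrochloride, Cl.CNOC
Why: Carbodiimide-mediated amide coupling through the HOBt active ester forms the Weinreb amide, the amine outcompeting the free phenol for the activated acid.

Step 8
Reactants: 15 3-(4-hydroxyphenyl)-N-methoxy-N-methylpropanamide
Product: 16 N-methoxy-3-[4-(methoxymethoxy)phenyl]-N-methylpropanamide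
Conditions: MOMCl, i-Pr2NEt, CH2Cl2, 0 °C to rt
Reagents that add atoms: chloromethyl methyl ether (MOMCl), COCCl
Why: Williamson-type O-alkylation of the phenol removes the only acidic proton of the amide before it meets the aryllithium and installs the same acetal as on ring A, so that one acid treatment can free both phenols at the end.

Step 9
Reactants: 13 6-bromo-7-(methoxymethoxy)-2,2-dimethyl-8-(3-methylbut-2-enyl)-2H-chromene; 16 N-methoxy-3-[4-(methoxymethoxy)phenyl]-N-methylpropanamide
Product: 19 1-[7-(methoxymethoxy)-2,2-dimethyl-8-(3-methylbut-2-enyl)-2H-chromen-6-yl]-3-[4-(methoxymethoxy)phenyl]propan-1-one, via aryllithium 17 (not isolated), via tetrahedral lithium adduct 18 (not isolated)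
Conditions: n-BuLi (1.05 equiv), THF, −78 °C; then 16, −78 → 0 °C; H2O
Reagents that add atoms: none
Why: Bromine–lithium exchange gives aryllithium 17, held by chelation to the neighbouring MOM oxygen, and the Weinreb ketone synthesis then stops at the chelated tetrahedral adduct 18, which releases the ketone only on quench so that no tertiary alcohol forms.

Step 10
Reactants: 19 1-[7-(methoxymethoxy)-2,2-dimethyl-8-(3-methylbut-2-enyl)-2H-chromen-6-yl]-3-[4-(methoxymethoxy)phenyl]propan-1-one
Product: 20 1-[7-hydroxy-2,2-dimethyl-8-(3-methylbut-2-enyl)-2H-chromen-6-yl]-3-(4-hydroxyphenyl)propan-1-one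
Conditions: HCl (3 M aq., cat.), MeOH, rt to 40 °C
Reagents that add atoms: none
Why: Acid-catalysed acetal methanolysis (MOM ether cleavage) frees both phenols, the MOM group ortho to the ketone leaving first with hydrogen-bond assistance, while the electron-poor acylated ring A tempers protonation of the chromene and prenyl alkenes under dilute HCl.

**Compound list**

1 | 4-bromoresorcinol (4-bromobenzene-1,3-diol) | Oc1ccc(Br)c(O)c1 | starting material
2 | ethyl propiolate | CCOC(=O)C#C | starting material
3 | 6-bromo-7-hydroxy-2H-chromen-2-one | O=C1C=Cc2cc(Br)c(O)cc2O1 | intermediate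
4 | 3-chloro-3-methylbut-1-yne | CC(C)(Cl)C#C | starting material
5 | 6-bromo-7-[(2-methylbut-3-yn-2-yl)oxy]-2H-chromen-2-one | O=C1C=Cc2cc(Br)c(OC(C)(C)C#C)cc2O1 | intermediate
6 | 6-bromo-7-[(2-methylbut-3-en-2-yl)oxy]-2H-chromen-2-one | O=C1C=Cc2cc(Br)c(OC(C)(C)C=C)cc2O1 | intermediate
7 | 6-bromo-8-(3-methylbut-2-enyl)-8H-chromene-2,7-dione (racemic ortho-dienone, not isolated) | O=C1C=CC2=C(O1)C(CC=C(C)C)C(=O)C(Br)=C2 | intermediate
8 | 6-bromo-7-hydroxy-8-(3-methylbut-2-enyl)-2H-chromen-2-one | O=C1C=Cc2cc(Br)c(O)c(CC=C(C)C)c2O1 | intermediate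
9 | 6-bromo-7-(methoxymethoxy)-8-(3-methylbut-2-enyl)-2H-chromen-2-one | COCOc1c(Br)cc2C=CC(=O)Oc2c1CC=C(C)C | intermediate
10 | methyllithium | [Li]C | starting material
11 | lithium 4-bromo-3-(methoxymethoxy)-2-(3-methylbut-2-enyl)-6-[(Z)-3-oxobut-1-enyl]phenolate (not isolated) | CC(=O)/C=C\c1cc(Br)c(OCOC)c(CC=C(C)C)c1O[Li] | intermediate
12 | 4-bromo-6-[(Z)-3-hydroxy-3-methylbut-1-enyl]-3-(methoxymethoxy)-2-(3-methylbut-2-enyl)phenol (not isolated) | CC(C)(O)/C=C\c1cc(Br)c(OCOC)c(CC=C(C)C)c1O | intermediate
13 | 6-bromo-7-(methoxymethoxy)-2,2-dimethyl-8-(3-methylbut-2-enyl)-2H-chromene | COCOc1c(Br)cc2C=CC(C)(C)Oc2c1CC=C(C)C | intermediate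
14 | 3-(4-hydroxyphenyl)propanoic acid | O=C(O)CCc1ccc(O)cc1 | starting material
15 | 3-(4-hydroxyphenyl)-N-methoxy-N-methylpropanamide | CON(C)C(=O)CCc1ccc(O)cc1 | intermediate
16 | N-methoxy-3-[4-(methoxymethoxy)phenyl]-N-methylpropanamide | CON(C)C(=O)CCc1ccc(OCOC)cc1 | intermediate
17 | [7-(methoxymethoxy)-2,2-dimethyl-8-(3-methylbut-2-enyl)-2H-chromen-6-yl]lithium (not isolated) | [Li]c1cc2C=CC(C)(C)Oc2c(CC=C(C)C)c1OCOC | intermediate
18 | lithium 1-[methoxy(methyl)amino]-1-[7-(methoxymethoxy)-2,2-dimethyl-8-(3-methylbut-2-enyl)-2H-chromen-6-yl]-3-[4-(methoxymethoxy)phenyl]propan-1-olate (racemic, not isolated) | CON(C)C(O[Li])(CCc1ccc(OCOC)cc1)c1cc2C=CC(C)(C)Oc2c(CC=C(C)C)c1OCOC | intermediate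
19 | 1-[7-(methoxymethoxy)-2,2-dimethyl-8-(3-methylbut-2-enyl)-2H-chromen-6-yl]-3-[4-(methoxymethoxy)phenyl]propan-1-one | COCOc1ccc(CCC(=O)c2cc3C=CC(C)(C)Oc3c(CC=C(C)C)c2OCOC)cc1 | intermediate
20 | 1-[7-hydroxy-2,2-dimethyl-8-(3-methylbut-2-enyl)-2H-chromen-6-yl]-3-(4-hydroxyphenyl)propan-1-one | CC(C)=CCc1c(O)c(C(=O)CCc2ccc(O)cc2)cc2c1OC(C)(C)C=C2 | target

**Count and risks**

Total steps: 10. Longest linear sequence: 8 steps (steps 1 to 6, 9 and 10); steps 7 and 8 form the side branch.

Steps most likely to fail:

Step 6. What may go wrong: the second methyl addition may be overtaken by enolization of the intermediate methyl ketone or by conjugate addition at C4, and on warming MeLi may exchange the C6 bromine, so that mono-methylated or debrominated material results.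

Fallback: the gem-dimethyl carbon is brought in from the start instead of being made from a lactone carbonyl. The fallback sets out from 1. Acylation and oxa-Michael closure with 3-methylbut-2-enoic acid in MeSO3H/P2O5 at 70 °C should give 6-bromo-7-hydroxy-2,2-dimethylchroman-4-one F1, with the regiochemistry of step 1 (attack para to one hydroxyl). The 7-OH is then taken through the chemistry of steps 2 to 5. Copper-catalysed etherification with 4 should give 6-bromo-2,2-dimethyl-7-[(2-methylbut-3-yn-2-yl)oxy]chroman-4-one F2, and Lindlar semihydrogenation 6-bromo-2,2-dimethyl-7-[(2-methylbut-3-en-2-yl)oxy]chroman-4-one F3. Claisen rearrangement then passes through the racemic, non-isolated 6-bromo-2,2-dimethyl-8-(3-methylbut-2-enyl)-3,8-dihydro-2H-chromene-4,7-dione F4 to 6-bromo-7-hydroxy-2,2-dimethyl-8-(3-methylbut-2-enyl)chroman-4-one F5. MOMCl with i-Pr2NEt protects this as 6-bromo-7-(methoxymethoxy)-2,2-dimethyl-8-(3-methylbut-2-enyl)chroman-4-one F6. NaBH4 in MeOH should reduce the ketone to racemic 6-bromo-7-(methoxymethoxy)-2,2-dimethyl-8-(3-methylbut-2-enyl)chroman-4-ol F7. Dehydration of this benzylic alcohol with catalytic p-TsOH in toluene at 60 °C returns to the route at 13.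

Step 4. What may go wrong: the tertiary allyl ether may fragment back to phenol 3 with loss of isoprene faster than it rearranges, and the ortho-prenyl phenol, once formed, may cyclize or rearrange further at the reaction temperature.

Fallback: the prenyl group is built from a primary allyl group, which has no tertiary C–O bond to ionize. The fallback sets out from 3. Allyl bromide and K2CO3 in refluxing acetone should give 7-(allyloxy)-6-bromo-2H-chromen-2-one F8. Claisen rearrangement in PhNEt2 at 200 °C passes through the racemic, non-isolated 6-bromo-8-(prop-2-enyl)-8H-chromene-2,7-dione F9 to 8-allyl-6-bromo-7-hydroxy-2H-chromen-2-one F10. Olefin cross-metathesis with excess 2-methylbut-2-ene and the second-generation Grubbs catalyst (H2IMes)(PCy3)Cl2Ru=CHPh in CH2Cl2 at 40 °C exchanges the terminal CH2 for CMe2 and returns to the route at 8.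

Step 10. What may go wrong: during the slower cleavage of the non-chelated ring-B MOM ether, acid may add the freed 7-OH across the neighbouring prenyl alkene or add methanol to, or oligomerize, the chromene alkene.

Fallback: the two protecting groups are made orthogonal so that acid is needed only for the easily cleaved chelated acetal. The fallback sets out from 15. TBSCl and imidazole in DMF should give 3-[4-(tert-butyldimethylsilyloxy)phenyl]-N-methoxy-N-methylpropanamide F11. Aryllithium 17, generated from 13 as in step 9, adds to F11 to give the racemic, non-isolated lithium 3-[4-(tert-butyldimethylsilyloxy)phenyl]-1-[methoxy(methyl)amino]-1-[7-(methoxymethoxy)-2,2-dimethyl-8-(3-methylbut-2-enyl)-2H-chromen-6-yl]propan-1-olate F12. Aqueous quench releases 3-[4-(tert-butyldimethylsilyloxy)phenyl]-1-[7-(methoxymethoxy)-2,2-dimethyl-8-(3-methylbut-2-enyl)-2H-chromen-6-yl]propan-1-one F13. Brief treatment with dilute HCl in MeOH at 0 °C should remove only the MOM group ortho to the ketone and give 3-[4-(tert-butyldimethylsilyloxy)phenyl]-1-[7-hydroxy-2,2-dimethyl-8-(3-methylbut-2-enyl)-2H-chromen-6-yl]propan-1-one F14. TBAF buffered with AcOH in THF at 0 °C then cleaves the silyl ether and returns to the route at 20.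

**Further compounds**

F1 | step 6 | 6-bromo-7-hydroxy-2,2-dimethylchroman-4-one | CC1(C)CC(=O)c2cc(Br)c(O)cc2O1
F2 | step 6 | 6-bromo-2,2-dimethyl-7-[(2-methylbut-3-yn-2-yl)oxy]chroman-4-one | CC1(C)CC(=O)c2cc(Br)c(OC(C)(C)C#C)cc2O1
F3 | step 6 | 6-bromo-2,2-dimethyl-7-[(2-methylbut-3-en-2-yl)oxy]chroman-4-one | CC1(C)CC(=O)c2cc(Br)c(OC(C)(C)C=C)cc2O1
F4 | step 6 | 6-bromo-2,2-dimethyl-8-(3-methylbut-2-enyl)-3,8-dihydro-2H-chromene-4,7-dione (racemic, not isolated) | CC1(C)CC(=O)C2=C(O1)C(CC=C(C)C)C(=O)C(Br)=C2
F5 | step 6 | 6-bromo-7-hydroxy-2,2-dimethyl-8-(3-methylbut-2-enyl)chroman-4-one | CC(C)=CCc1c(O)c(Br)cc2c1OC(C)(C)CC2=O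
F6 | step 6 | 6-bromo-7-(methoxymethoxy)-2,2-dimethyl-8-(3-methylbut-2-enyl)chroman-4-one | COCOc1c(Br)cc2C(=O)CC(C)(C)Oc2c1CC=C(C)C
F7 | step 6 | 6-bromo-7-(methoxymethoxy)-2,2-dimethyl-8-(3-methylbut-2-enyl)chroman-4-ol (racemic) | COCOc1c(Br)cc2C(O)CC(C)(C)Oc2c1CC=C(C)C
F8 | step 4 | 7-(allyloxy)-6-bromo-2H-chromen-2-one | O=C1C=Cc2cc(Br)c(OCC=C)cc2O1
F9 | step 4 | 6-bromo-8-(prop-2-enyl)-8H-chromene-2,7-dione (racemic, not isolated) | O=C1C=CC2=C(O1)C(CC=C)C(=O)C(Br)=C2
F10 | step 4 | 8-allyl-6-bromo-7-hydroxy-2H-chromen-2-one | O=C1C=Cc2cc(Br)c(O)c(CC=C)c2O1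
F11 | step 10 | 3-[4-(tert-butyldimethylsilyloxy)phenyl]-N-methoxy-N-methylpropanamide | CON(C)C(=O)CCc1ccc(O[Si](C)(C)C(C)(C)C)cc1
F12 | step 10 | lithium 3-[4-(tert-butyldimethylsilyloxy)phenyl]-1-[methoxy(methyl)amino]-1-[7-(methoxymethoxy)-2,2-dimethyl-8-(3-methylbut-2-enyl)-2H-chromen-6-yl]propan-1-olate (racemic, not isolated) | CON(C)C(O[Li])(CCc1ccc(O[Si](C)(C)C(C)(C)C)cc1)c1cc2C=CC(C)(C)Oc2c(CC=C(C)C)c1OCOC
F13 | step 10 | 3-[4-(tert-butyldimethylsilyloxy)phenyl]-1-[7-(methoxymethoxy)-2,2-dimethyl-8-(3-methylbut-2-enyl)-2H-chromen-6-yl]propan-1-one | CC(C)=CCc1c(OCOC)c(C(=O)CCc2ccc(O[Si](C)(C)C(C)(C)C)cc2)cc2c1OC(C)(C)C=C2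
F14 | step 10 | 3-[4-(tert-butyldimethylsilyloxy)phenyl]-1-[7-hydroxy-2,2-dimethyl-8-(3-methylbut-2-enyl)-2H-chromen-6-yl]propan-1-one | CC(C)=CCc1c(O)c(C(=O)CCc2ccc(O[Si](C)(C)C(C)(C)C)cc2)cc2c1OC(C)(C)C=C2
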